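**Retrosynthetic overview**

1. Enabling feature: in ring B (C5–C6–C7–C8–C1–C9) the unit C6–C7(prenyl)–C8(Me2) is a second lavandulyl group on C5, of configuration opposite to the intact C5 side chain, and C9 (between C5 and C1) bears oxygen. C8 can therefore be parked on O9 as a six-membered cyclic enol ether and moved to the neighbouring carbon C1 by a 1,3-O-to-C shift.
2. Disconnections: C1–C8 (ring B, last) ⇒ pyran-fused dienone; C1–prenyl ⇒ Stille coupling on a bromine placeholder; C5–lavandulyl ⇒ alkylative dearomatisation of a 6-aroylchroman with (R)-lavandulyl triflate, trans to the C7 prenyl group (1,3-relay through the temporary pyran).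
3. The chroman ⇒ brominated acylphloroglucinol + (S)-lavandulyl triflate (C-alkylation, then hydroalkoxylation onto the hydroxyl para to the ketone). Both lavandulols come from Evans alkylations, the benzophenone from a Houben–Hoesch reaction.
4. Ring order: the aryl ring and ring A (phloroglucinol) are bought; the temporary pyran is made in step 13; ring B is closed last in step 16, which also removes the pyran.

Key step: step 16

Remark: ring atoms are numbered as in the bicyclo[3.3.1]nonane core (C1 prenyl bridgehead, C2–C3–C4 enolised diketone with the aroyl group on C3, C5 lavandulyl bridgehead, C6 CH2, C7 CH-prenyl, C8 CMe2, C9 bridging ketone, O9 the oxygen on C9); enolised triketones are drawn as one tautomer.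

**Route**

Step 1
Reactants: 1 (S)-4-benzyloxazolidin-2-one; 2 3-methylbut-2-enoyl chloride
Product: 3 (S)-4-benzyl-3-(3-methylbut-2-enoyl)oxazolidin-2-one
Conditions: n-BuLi, THF, −78 °C; then 2, −78 to 0 °C
Reagents that add atoms: 3-methylbut-2-enoyl chloride (2), CC(C)=CC(Cl)=O
Why: N-acylation of the lithiated oxazolidinone by the acid chloride (nucleophilic acyl substitution); no stereocentre is formed.

Step 2
Reactants: 3 (S)-4-benzyl-3-(3-methylbut-2-enoyl)oxazolidin-2-one; 4 prenyl bromide
Product: 5 (S)-4-benzyl-3-[(2S)-5-methyl-2-(prop-1-en-2-yl)hex-4-enoyl]oxazolidin-2-one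
Conditions: NaN(SiMe3)2, THF, −78 °C; then 4, −78 to −40 °C
Reagents that add atoms: prenyl bromide (4), CC(C)=CCBr
Why: Evans asymmetric alkylation in its deconjugative form: γ-deprotonation should give the chelated Z-dienolate, which is alkylated at the α-carbon on the face opposite the benzyl group, so the auxiliary sets the (2S) centre and the double bond ends up as the isopropenyl group.

Step 3
Reactants: 5 (S)-4-benzyl-3-[(2S)-5-methyl-2-(prop-1-en-2-yl)hex-4-enoyl]oxazolidin-2-one
Product: 6 (S)-lavandulol
Conditions: LiBH4, H2O (1 equiv), Et2O, 0 °C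
Reagents that add atoms: none
Why: reductive cleavage of the N-acyloxazolidinone (hydride reduction) under non-basic conditions, so the stereocentre next to the isopropenyl group should neither epimerise nor move into conjugation; the auxiliary is recovered.

Step 4
Reactants: 6 (S)-lavandulol; 7 trifluoromethanesulfonic anhydride
Product: 8 (S)-lavandulyl triflate
Conditions: 2,6-lutidine, CH2Cl2, −78 °C; used at once
Reagents that add atoms: trifluoromethanesulfonic anhydride (7), O=S(=O)(OS(=O)(=O)C(F)(F)F)C(F)(F)F
Why: O-sulfonylation of the primary alcohol; the stereocentre is not involved, and a triflate is needed because the β-branched primary carbon is a sluggish electrophile.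

Step 5
Reactants: 9 (R)-4-benzyloxazolidin-2-one; 2 3-methylbut-2-enoyl chloride
Product: 10 (R)-4-benzyl-3-(3-methylbut-2-enoyl)oxazolidin-2-one
Conditions: n-BuLi, THF, −78 °C; then 2, −78 to 0 °C
Reagents that add atoms: 3-methylbut-2-enoyl chloride (2), CC(C)=CC(Cl)=O
Why: the same N-acylation as in step 1 with the enantiomeric auxiliary; no stereocentre is formed.

Step 6
Reactants: 10 (R)-4-benzyl-3-(3-methylbut-2-enoyl)oxazolidin-2-one; 4 prenyl bromide
Product: 11 (R)-4-benzyl-3-[(2R)-5-methyl-2-(prop-1-en-2-yl)hex-4-enoyl]oxazolidin-2-one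
Conditions: NaN(SiMe3)2, THF, −78 °C; then 4, −78 to −40 °C
Reagents that add atoms: prenyl bromide (4), CC(C)=CCBr
Why: deconjugative Evans asymmetric alkylation as in step 2; the enantiomeric auxiliary shields the other face of the Z-dienolate and sets the (2R) centre.

Step 7
Reactants: 11 (R)-4-benzyl-3-[(2R)-5-methyl-2-(prop-1-en-2-yl)hex-4-enoyl]oxazolidin-2-one
Product: 12 (R)-lavandulol
Conditions: LiBH4, H2O (1 equiv), Et2O, 0 °C
Reagents that add atoms: none
Why: reductive cleavage of the imide (hydride reduction) as in step 3, without epimerisation of the stereocentre.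

Step 8
Reactants: 12 (R)-lavandulol; 7 trifluoromethanesulfonic anhydride
Product: 13 (R)-lavandulyl triflate
Conditions: 2,6-lutidine, CH2Cl2, −78 °C; used at once
Reagents that add atoms: trifluoromethanesulfonic anhydride (7), O=S(=O)(OS(=O)(=O)C(F)(F)F)C(F)(F)F
Why: O-sulfonylation of the primary alcohol as in step 4; the stereocentre is not involved.

Step 9
Reactants: 14 3-hydroxybenzonitrile; 15 pivaloyl chloride
Product: 16 3-cyanophenyl pivalate
Conditions: Et3N, 4-(dimethylamino)pyridine (cat.), CH2Cl2, 0 °C
Reagents that add atoms: pivaloyl chloride (15), CC(C)(C)C(Cl)=O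
Why: esterification of the phenol; the pivalate has no α-hydrogen and is hindered, so it should survive the amide bases, phenoxides, palladium catalysis and silyl triflate used later.

Step 10
Reactants: 16 3-cyanophenyl pivalate; 17 phloroglucinol
Product: 19 3-(2,4,6-trihydroxybenzoyl)phenyl pivalate, via ketiminium chloride 18 (not isolated)
Conditions: ZnCl2, HCl (gas), Et2O, 0 °C; then H2O, 100 °C
Reagents that add atoms: water, O
Why: Houben–Hoesch reaction: the activated nitrile acylates the very electron-rich phloroglucinol once, and hydrolysis of the ketiminium salt gives the aryl ketone; no stereocentre.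

Step 11
Reactants: 19 3-(2,4,6-trihydroxybenzoyl)phenyl pivalate; 20 N-bromosuccinimide
Product: 21 3-(3-bromo-2,4,6-trihydroxybenzoyl)phenyl pivalate
Conditions: 20 (1.0 equiv), THF, −78 °C
Reagents that add atoms: N-bromosuccinimide (20), O=C1CCC(=O)N1Br
Why: electrophilic aromatic bromination of the phloroglucinol ring with one equivalent of reagent; the bromine is the placeholder for the C1 prenyl group and blocks this carbon against later alkylation.

Step 12
Reactants: 21 3-(3-bromo-2,4,6-trihydroxybenzoyl)phenyl pivalate; 8 (S)-lavandulyl triflate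
Product: 22 3-{3-bromo-2,4,6-trihydroxy-5-[(2R)-5-methyl-2-(prop-1-en-2-yl)hex-4-enyl]benzoyl}phenyl pivalate
Conditions: LiN(SiMe3)2 (3.1 equiv), THF, −78 °C; then 8, −78 to 0 °C
Reagents that add atoms: (S)-lavandulyl triflate (8), C=C(C)[C@H](CC=C(C)C)COS(=O)(=O)C(F)(F)F
Why: C-alkylation of the acylphloroglucinol polyanion by a primary triflate (SN2) at the only unsubstituted ring carbon; the stereocentre of the triflate is not at the reacting carbon and is carried over unchanged (it becomes C7).

Step 13
Reactants: 22 3-{3-bromo-2,4,6-trihydroxy-5-[(2R)-5-methyl-2-(prop-1-en-2-yl)hex-4-enyl]benzoyl}phenyl pivalate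
Product: 23 3-{[(3R)-8-bromo-5,7-dihydroxy-2,2-dimethyl-3-(3-methylbut-2-enyl)chroman-6-yl]carbonyl}phenyl pivalate
Conditions: (CF3)2CHOH, 50 °C, no added acid
Reagents that add atoms: none
Why: intramolecular Markovnikov hydroalkoxylation of the isopropenyl group (phenol–alkene cyclisation to a 2,2-dimethylchroman): in the ionising solvent the most acidic hydroxyl (para to the ketone, further acidified by the ortho bromine) should protonate the alkene and capture the tertiary cation within the contact ion pair, while the two ortho hydroxyls are less acidic and chelated to the ketone; no new stereocentre is formed.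

Step 14
Reactants: 23 the chroman of step 13; 13 (R)-lavandulyl triflate
Product: 24 (3R)-8-bromo-5-hydroxy-2,2-dimethyl-3-(3-methylbut-2-enyl)-4a-[(2S)-5-methyl-2-(prop-1-en-2-yl)hex-4-enyl]-6-[3-(pivaloyloxy)benzoyl]-3,4-dihydro-2H-chromen-7(4aH)-one (C4a chain trans to the C3 prenyl group)
Conditions: LiN(SiMe3)2 (2.1 equiv), THF, −78 °C; then 13, −78 to 0 °C
Reagents that add atoms: (R)-lavandulyl triflate (13), C=C(C)[C@@H](CC=C(C)C)COS(=O)(=O)C(F)(F)F
Why: alkylative dearomatisation of the acylphloroglucinol dianion with a primary triflate: bromine blocks C8 and the aroyl group blocks C6, so C-alkylation can only occur at the ring-fusion carbon C4a (C5 of the target), and the electrophile should enter through a chair-like transition state on the face opposite the pseudo-axial C2 methyl group and syn to the axial C3 hydrogen, which places the new chain trans to the equatorial prenyl group and so sets the quaternary stereocentre C5.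

Step 15
Reactants: 24 the bromo-dienone of step 14; 25 tributyl(3-methylbut-2-enyl)stannane
Product: 26 (3R)-5-hydroxy-2,2-dimethyl-3,8-bis(3-methylbut-2-enyl)-4a-[(2S)-5-methyl-2-(prop-1-en-2-yl)hex-4-enyl]-6-[3-(pivaloyloxy)benzoyl]-3,4-dihydro-2H-chromen-7(4aH)-one
Conditions: Pd(PPh3)4 (10 mol %), CuI (20 mol %), Et3N (1.2 equiv), DMF, 50 °C
Reagents that add atoms: tributyl(3-methylbut-2-enyl)stannane (25), CC(C)=CC[Sn](CCCC)(CCCC)CCCC
Why: Stille coupling of the 2-bromo-3-alkoxyenone (oxidative addition to zerovalent palladium) with the prenylstannane, which should transfer the allyl group without transposition; Et3N keeps the acidic enol as its ammonium salt so that it cannot protodestannylate the reagent, and no stereocentre is touched.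

Step 16
Reactants: 26 the pyran-fused dienone of step 15
Product: 29 pivalate of the target (bicyclo[3.3.1]nonane core complete), via silyl dienol ether 27 (not isolated), via silylated bicycle 28 (not isolated)
Conditions: Me3SiOTf (1.5 equiv), 2,6-di-tert-butyl-4-methylpyridine (2 equiv), CH2Cl2, −78 to −20 °C; then H2O
Reagents that add atoms: none
Why: Proposed new method: silylation of the enol gives 27, in which Me3SiOTf activation of the C2 carbonyl makes O9 the oxygen of a vinylogous silyl ester, so the tertiary C8–O9 bond ionises to a carbocation held by the C5–C6–C7 tether in a contact ion pair with a bis-silyl dienolate whose nucleophilic terminus is C1; recombination at C1 forms the C1–C8 bond between two fully substituted carbons and turns C9 into the bridging ketone, i.e. a Lewis-acid 1,3-O-to-C shift that contracts the six-membered cyclic enol ether to the six-membered carbocycle (ring B). The closest known reactions are the Lewis-acid 1,3-O-to-C rearrangement of enol ethers (Petasis–Ferrier-type ring contraction), the SN1 tert-alkylation of silyl enol ethers by tertiary carbocations, and the biomimetic cationic cyclisation of dearomatised acylphloroglucinols, which makes the same C1–C8 bond from a tertiary cation. Ring B closes in a 6-(enolexo) mode by attack of C1 on the cation, the atoms C5, C6, C7 and C8 being carried over unchanged from the pyran. The new quaternary stereocentre C1 is controlled by the tether: C8 can reach C1 only on the face of ring A on which C6 leaves C5, so C1 is relayed from C5, and the endo orientation of the C7 prenyl group follows from the trans C5/C7 relationship set in step 14. The step needs C- over O-recapture (O-recapture only regenerates 27, C–C formation is irreversible), C1 over C3 (C3 carries the aroyl group and is remote from the ion pair born at O9) and no E1 loss of a proton from the cation (this would give an achiral C5 bis-lavandulyl compound and erase the difference between the two chains); aprotic conditions, a hindered pyridine and low temperature should secure this and leave the isopropenyl and prenyl groups untouched.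

Step 17
Reactants: 29 pivalate of the target
Product: 30 target CNP0103487.1
Conditions: K2CO3, MeOH, 23 °C; then aqueous NH4Cl
Reagents that add atoms: none
Why: base-mediated methanolysis of the aryl pivalate (transesterification); the enolised triketone is present as its inert enolate and no stereocentre is epimerisable.

**Compound list**

1 | (S)-4-benzyloxazolidin-2-one | O=C1N[C@@H](Cc2ccccc2)CO1 | starting material
2 | 3-methylbut-2-enoyl chloride | CC(C)=CC(Cl)=O | starting material
3 | (S)-4-benzyl-3-(3-methylbut-2-enoyl)oxazolidin-2-one | CC(C)=CC(=O)N1[C@@H](Cc2ccccc2)COC1=O | intermediate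
4 | prenyl bromide (1-bromo-3-methylbut-2-ene) | CC(C)=CCBr | starting material
5 | (S)-4-benzyl-3-[(2S)-5-methyl-2-(prop-1-en-2-yl)hex-4-enoyl]oxazolidin-2-one | C=C(C)[C@H](CC=C(C)C)C(=O)N1[C@@H](Cc2ccccc2)COC1=O | intermediate
6 | (S)-lavandulol, (2S)-5-methyl-2-(prop-1-en-2-yl)hex-4-en-1-ol | C=C(C)[C@H](CC=C(C)C)CO | intermediate
7 | trifluoromethanesulfonic anhydride | O=S(=O)(OS(=O)(=O)C(F)(F)F)C(F)(F)F | starting material
8 | (S)-lavandulyl triflate | C=C(C)[C@H](CC=C(C)C)COS(=O)(=O)C(F)(F)F | intermediate
9 | (R)-4-benzyloxazolidin-2-one | O=C1N[C@H](Cc2ccccc2)CO1 | starting material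
10 | (R)-4-benzyl-3-(3-methylbut-2-enoyl)oxazolidin-2-one | CC(C)=CC(=O)N1[C@H](Cc2ccccc2)COC1=O | intermediate
11 | (R)-4-benzyl-3-[(2R)-5-methyl-2-(prop-1-en-2-yl)hex-4-enoyl]oxazolidin-2-one | C=C(C)[C@@H](CC=C(C)C)C(=O)N1[C@H](Cc2ccccc2)COC1=O | intermediate
12 | (R)-lavandulol, (2R)-5-methyl-2-(prop-1-en-2-yl)hex-4-en-1-ol | C=C(C)[C@@H](CC=C(C)C)CO | intermediate
13 | (R)-lavandulyl triflate | C=C(C)[C@@H](CC=C(C)C)COS(=O)(=O)C(F)(F)F | intermediate
14 | 3-hydroxybenzonitrile | N#Cc1cccc(O)c1 | starting material
15 | pivaloyl chloride | CC(C)(C)C(Cl)=O | starting material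
16 | 3-cyanophenyl pivalate | CC(C)(C)C(=O)Oc1cccc(C#N)c1 | intermediate
17 | phloroglucinol | Oc1cc(O)cc(O)c1 | starting material
18 | [3-(pivaloyloxy)phenyl](2,4,6-trihydroxyphenyl)methaniminium chloride | CC(C)(C)C(=O)Oc1cccc(c1)C(=[NH2+])c1c(O)cc(O)cc1O.[Cl-] | intermediate (not isolated)
19 | 3-(2,4,6-trihydroxybenzoyl)phenyl pivalate | CC(C)(C)C(=O)Oc1cccc(c1)C(=O)c1c(O)cc(O)cc1O | intermediate
20 | N-bromosuccinimide | O=C1CCC(=O)N1Br | starting material
21 | 3-(3-bromo-2,4,6-trihydroxybenzoyl)phenyl pivalate | CC(C)(C)C(=O)Oc1cccc(c1)C(=O)c1c(O)cc(O)c(Br)c1O | intermediate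
22 | 3-{3-bromo-2,4,6-trihydroxy-5-[(2R)-5-methyl-2-(prop-1-en-2-yl)hex-4-enyl]benzoyl}phenyl pivalate (side chain from (S)-lavandulol) | CC(C)(C)C(=O)Oc1cccc(c1)C(=O)c1c(O)c(Br)c(O)c(C[C@@H](CC=C(C)C)C(C)=C)c1O | intermediate
23 | 3-{[(3R)-8-bromo-5,7-dihydroxy-2,2-dimethyl-3-(3-methylbut-2-enyl)chroman-6-yl]carbonyl}phenyl pivalate | CC(C)(C)C(=O)Oc1cccc(c1)C(=O)c1c(O)c(Br)c2OC(C)(C)[C@H](CC=C(C)C)Cc2c1O | intermediate
24 | (3R)-8-bromo-5-hydroxy-2,2-dimethyl-3-(3-methylbut-2-enyl)-4a-[(2S)-5-methyl-2-(prop-1-en-2-yl)hex-4-enyl]-6-[3-(pivaloyloxy)benzoyl]-3,4-dihydro-2H-chromen-7(4aH)-one, C4a chain trans to the C3 prenyl group | C=C(C)[C@@H](CC=C(C)C)C[C@@]12C[C@@H](CC=C(C)C)C(C)(C)OC2=C(Br)C(=O)C(C(=O)c3cccc(OC(=O)C(C)(C)C)c3)=C1O | intermediate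
25 | tributyl(3-methylbut-2-enyl)stannane | CC(C)=CC[Sn](CCCC)(CCCC)CCCC | starting material
26 | (3R)-5-hydroxy-2,2-dimethyl-3,8-bis(3-methylbut-2-enyl)-4a-[(2S)-5-methyl-2-(prop-1-en-2-yl)hex-4-enyl]-6-[3-(pivaloyloxy)benzoyl]-3,4-dihydro-2H-chromen-7(4aH)-one, C4a chain trans to the C3 prenyl group | C=C(C)[C@@H](CC=C(C)C)C[C@@]12C[C@@H](CC=C(C)C)C(C)(C)OC2=C(CC=C(C)C)C(=O)C(C(=O)c3cccc(OC(=O)C(C)(C)C)c3)=C1O | intermediate
27 | 5-O-trimethylsilyl dienol ether of 26 | C=C(C)[C@@H](CC=C(C)C)C[C@@]12C[C@@H](CC=C(C)C)C(C)(C)OC2=C(CC=C(C)C)C(=O)C(C(=O)c3cccc(OC(=O)C(C)(C)C)c3)=C1O[Si](C)(C)C | intermediate (not isolated)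
28 | O-trimethylsilyl enol ether of 29 | C=C(C)[C@@H](CC=C(C)C)C[C@@]12C[C@@H](CC=C(C)C)C(C)(C)[C@@](CC=C(C)C)(C(=O)C(C(=O)c3cccc(OC(=O)C(C)(C)C)c3)=C1O[Si](C)(C)C)C2=O | intermediate (not isolated)
29 | pivalate of the target: the target with its aryl hydroxyl as the 2,2-dimethylpropanoate, same configuration at all four stereocentres | C=C(C)[C@@H](CC=C(C)C)C[C@@]12C[C@@H](CC=C(C)C)C(C)(C)[C@@](CC=C(C)C)(C(=O)C(C(=O)c3cccc(OC(=O)C(C)(C)C)c3)=C1O)C2=O | intermediate
30 | target CNP0103487.1: (1S,5R,7R)-3-[hydroxy(3-hydroxyphenyl)methylidene]-6,6-dimethyl-5,7-bis(3-methylbut-2-enyl)-1-[(2S)-5-methyl-2-(prop-1-en-2-yl)hex-4-enyl]bicyclo[3.3.1]nonane-2,4,9-trione, drawn as its endocyclic enol tautomer (systematic numbering, C1 being the lavandulyl bridgehead) | C=C(C)[C@@H](CC=C(C)C)C[C@@]12C[C@@H](CC=C(C)C)C(C)(C)[C@@](CC=C(C)C)(C(=O)C(C(=O)c3cccc(O)c3)=C1O)C2=O | target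

**Step count**

Total: 17 steps. Longest linear sequence: 10 steps (steps 1–4, then 12–17, from auxiliary 1).

**Steps most likely to fail**

Step 16 (Proposed new method). What may go wrong: after ionisation the tertiary cation may lose a proton (E1), undergo a 1,2-hydride shift from C7, or be recaptured only at oxygen, so that the C1–C8 bond does not form. The fallback uses the known Brønsted-acid manifold and sets out from 26. O-Methylation with Me3SiCHN2 (MeOH/toluene, 0 °C) gives the methyl enol ether of 26 F1. Neat HCO2H at 23 °C is the known biomimetic cationic cyclisation of methyl enol ethers of dearomatised acylphloroglucinols; here the tertiary cation would arise by solvolysis of the cyclic enol ether, O-recapture being reversible and C1–C8 bond formation not, and it should give the methyl enol ether of 29 F2. LiOH in dioxane/water at 90 °C then cleaves the methyl enol ether and the pivalate together, and the route is rejoined at 30.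

Step 13. What may go wrong: poor site selectivity between the two hydroxyls that flank the side chain; closure onto the hydroxyl next to the ketone would give the angular chroman and, after steps 14–16, the C7-epimeric series. The fallback controls the site by protecting groups and sets out from 22. Ac2O/pyridine gives the triacetate of 22 F3. Imidazole in MeOH at 0 °C should remove only the most activated acetate, the one para to the ketone, to give the 2,6-diacetate of 22 F4 with the para hydroxyl free. A sulfonic acid resin in CH2Cl2 at 0 °C closes the only free hydroxyl onto the isopropenyl group to give the diacetate of 23 F5. K2CO3 in MeOH at 0 °C removes the two aryl acetates faster than the pivalate, and the route is rejoined at 23.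

Step 15. What may go wrong: slow oxidative addition at the hindered, enolate-bearing vinyl bromide, protodestannylation of the reagent by the acidic enol, or allylic transposition during transfer of the prenyl group. The fallback drops halogen and cross-coupling and sets out from 19. C-Alkylation with 8 under the conditions of step 12 (mono- and bis-alkylated material separated) gives the debromo analogue of 22 F6. (CF3)2CHOH at 50 °C gives the debromo analogue of 23 F7. Classical C-prenylation with prenyl bromide 4 and aqueous KOH at 0 °C at the only free ring carbon gives the 8-prenyl analogue of 23 F8. Alkylative dearomatisation with 13 under the conditions of step 14 then rejoins the route at 26; this relies on the preference for the tied-back ring-fusion carbon, and the isomer from attack at the prenyl-bearing carbon is removed by chromatography.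

Further compounds
F1 | step 16 | methyl enol ether of 26 | C=C(C)[C@@H](CC=C(C)C)C[C@@]12C[C@@H](CC=C(C)C)C(C)(C)OC2=C(CC=C(C)C)C(=O)C(C(=O)c3cccc(OC(=O)C(C)(C)C)c3)=C1OC
F2 | step 16 | methyl enol ether of 29 | C=C(C)[C@@H](CC=C(C)C)C[C@@]12C[C@@H](CC=C(C)C)C(C)(C)[C@@](CC=C(C)C)(C(=O)C(C(=O)c3cccc(OC(=O)C(C)(C)C)c3)=C1OC)C2=O
F3 | step 13 | triacetate of 22 | CC(C)(C)C(=O)Oc1cccc(c1)C(=O)c1c(OC(C)=O)c(Br)c(OC(C)=O)c(C[C@@H](CC=C(C)C)C(C)=C)c1OC(C)=O
F4 | step 13 | 2,6-diacetate of 22 | CC(C)(C)C(=O)Oc1cccc(c1)C(=O)c1c(OC(C)=O)c(Br)c(O)c(C[C@@H](CC=C(C)C)C(C)=C)c1OC(C)=O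
F5 | step 13 | diacetate of 23 | CC(C)(C)C(=O)Oc1cccc(c1)C(=O)c1c(OC(C)=O)c(Br)c2OC(C)(C)[C@H](CC=C(C)C)Cc2c1OC(C)=O
F6 | step 15 | debromo analogue of 22 | CC(C)(C)C(=O)Oc1cccc(c1)C(=O)c1c(O)cc(O)c(C[C@@H](CC=C(C)C)C(C)=C)c1O
F7 | step 15 | debromo analogue of 23 | CC(C)(C)C(=O)Oc1cccc(c1)C(=O)c1c(O)cc2OC(C)(C)[C@H](CC=C(C)C)Cc2c1O
F8 | step 15 | 8-prenyl analogue of 23 | CC(C)(C)C(=O)Oc1cccc(c1)C(=O)c1c(O)c(CC=C(C)C)c2OC(C)(C)[C@H](CC=C(C)C)Cc2c1O
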